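**Plan**

- Retrosynthesis: the two ring A benzyl ethers are removed last. Ring B is then cut at C1–C2 and C5–C6, giving methyl but-2-ynoate (C1, C6) and a C2–C5 ketene acetal diene whose C4 oxygen already bears the ring A acyl group.
- The diene is traced back through its O–Si bond to an enol ester. The enol ester C4–O–C(=O) bond is cut to methyl 2-methylacetoacetate and the ring A acid. The acid comes from 2,4-dihydroxy-3,6-dimethylbenzaldehyde (C5'–Cl bond, two O–benzyl bonds, aldehyde to acid).
- Enabling feature: ring B is a 2,4-dioxygenated benzoate. C2 (OH), C3 (Me), C4 (O-acyl) and C5 (H) form an acetoacetate-type four-carbon unit, and C1 (CO2Me) and C6 (Me) are the two alkyne carbons of a but-2-ynoate.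
- Forward: ring A is bought intact and dressed (Cl, benzyl ethers, CO2H). The four-carbon chain is joined to it as an enol ester and turned into the diene. Ring B, the only ring made, arises by Diels–Alder reaction and aromatisation, and debenzylation finishes the route.
- Stereochemistry: the target has no stereocentre and no stereogenic double bond. The enol ester and ketene acetal geometries and the acetal carbon of the cycloadduct are transient and disappear on aromatisation.

Key step: step 6

Assumption: the enol ester 8 is drawn as its expected major E isomer and the ketene acetal geometry of 9 is left open, since both are erased when ring B aromatises; aldehyde 1 is taken to be purchasable.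

**Route**

Step 1
Reactants: 1 2,4-dihydroxy-3,6-dimethylbenzaldehyde
Product: 2 5-chloro-2,4-dihydroxy-3,6-dimethylbenzaldehyde
Conditions: SO2Cl2 (1.05 equiv), Et2O, 0 °C to rt
Reagents that add atoms: sulfuryl chloride, O=S(=O)(Cl)Cl
Why: Electrophilic aromatic chlorination; C5 is the only unsubstituted ring carbon and lies ortho to the 4-OH and para to the 2-OH, so a single monochloride should form while the hydrogen-bonded aldehyde stays intact.

Step 2
Reactants: 2 5-chloro-2,4-dihydroxy-3,6-dimethylbenzaldehyde
Product: 3 2,4-bis(benzyloxy)-5-chloro-3,6-dimethylbenzaldehyde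
Conditions: BnBr (2.5 equiv), K2CO3 (3 equiv), DMF, 60 °C
Reagents that add atoms: benzyl bromide, BrCc1ccccc1
Why: Williamson ether synthesis; K2CO3 in warm DMF should benzylate both the flanked 4-OH and the aldehyde-chelated 2-OH, and benzyl ethers are chosen because they tolerate the acid chloride, the amide base and the heating of later steps and leave under neutral hydrogenolysis.

Step 3
Reactants: 3 2,4-bis(benzyloxy)-5-chloro-3,6-dimethylbenzaldehyde
Product: 4 2,4-bis(benzyloxy)-5-chloro-3,6-dimethylbenzoic acid
Conditions: NaClO2, NaH2PO4, 2-methylbut-2-ene, t-BuOH/THF/H2O, rt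
Reagents that add atoms: sodium chlorite, [Na+].[O-]Cl=O
Why: Pinnick (Lindgren) chlorite oxidation should convert the hindered, electron-rich aldehyde to the acid without touching the benzyl ethers, the alkene scavenging HOCl and the fully substituted ring offering no site for chlorination.

Step 4
Reactants: 4 2,4-bis(benzyloxy)-5-chloro-3,6-dimethylbenzoic acid; 5 methyl 2-methyl-3-oxobutanoate (methyl 2-methylacetoacetate, racemic)
Product: 8 methyl (E)-3-{[2,4-bis(benzyloxy)-5-chloro-3,6-dimethylbenzoyl]oxy}-2-methylbut-2-enoate, via acid chloride 6 (not isolated), via sodium enolate 7 (not isolated)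
Conditions: 4, (COCl)2 (1.3 equiv), N,N-dimethylformamide (cat.), CH2Cl2, 0 °C to rt, evaporate; 5, NaH (1.1 equiv), THF/DMPU, 0 °C; then 6 in THF, 0 °C to rt
Reagents that add atoms: none
Why: Acid chloride formation under Vilsmeier catalysis followed by O-acylation of a β-keto ester enolate; the α-methyl group, the dissociating co-solvent and the hindered, hard acyl chloride should all steer attack to the ketone oxygen (C-acylation would have to build a quaternary carbon) and favour the E enol ester.

Step 5
Reactants: 8 methyl (E)-3-{[2,4-bis(benzyloxy)-5-chloro-3,6-dimethylbenzoyl]oxy}-2-methylbut-2-enoate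
Product: 9 4-methoxy-3-methyl-4-(trimethylsilyloxy)buta-1,3-dien-2-yl 2,4-bis(benzyloxy)-5-chloro-3,6-dimethylbenzoate
Conditions: LiN(i-Pr)2 (1.1 equiv), Me3SiCl (1.5 equiv), THF, −78 °C, in situ quench; then 0 °C, pentane, filtration under argon
Reagents that add atoms: chlorotrimethylsilane, C[Si](C)(C)Cl
Why: Kinetic γ-deprotonation of the β-oxygenated enoate gives the extended ester dienolate, which the silyl chloride already present should trap on oxygen at −78 °C before acyl transfer or loss of carboxylate can compete (vinylogous silyl ketene acetal formation, as used for 1-alkoxy-1-siloxy dienes from β-alkoxy- and β-siloxycrotonates); the C4 methyl is the only acidic site conjugated to the ester, and the aroyl group has no α-hydrogen and is shielded by two ortho substituents.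

Step 6
Reactants: 9 4-methoxy-3-methyl-4-(trimethylsilyloxy)buta-1,3-dien-2-yl 2,4-bis(benzyloxy)-5-chloro-3,6-dimethylbenzoate; 10 methyl but-2-ynoate
Product: 12 methyl 4-{[2,4-bis(benzyloxy)-5-chloro-3,6-dimethylbenzoyl]oxy}-2-hydroxy-3,6-dimethylbenzoate, via cyclohexa-1,4-diene cycloadduct 11 (not isolated)
Conditions: 10 (5 equiv), PhMe, 110 °C, sealed tube; then 1 M HCl (aq), THF, rt
Reagents that add atoms: none
Why: The 1-methoxy-1-siloxy terminus raises the diene HOMO and places its largest coefficient on the CH2 carbon (C5), which should bond first to the methyl-bearing β-carbon of the ynoate (C6) in a thermal, asynchronous, normal-demand Diels–Alder reaction, with C2–C1 following, to give the cyclohexa-1,4-diene 11. The closest known reaction type is the resorcylate synthesis from 1-alkoxy-1,3-bis(siloxy)buta-1,3-dienes and alkynoates, with the ring A aroyloxy group standing here in place of the 3-siloxy group. Ring B is closed by the intermolecular [4+2] cycloaddition itself, both new bonds lying in the six-membered carbocycle. The only new stereocentre is the acetal carbon C2 of 11, formed as a racemate without control and destroyed when dilute acid opens the silyl methyl acetal to the dienone (methanol and trimethylsilanol leave) and C5–H enolises to give the C2 phenol. The step needs regioselectivity (CO2Me beside the new OH, methyl beside C5–H), which the polarisation of the ketene acetal against the ynoate secures, and chemoselective cleavage of the mixed acetal, which mild acid gives without harming the hindered aryl ester or the benzyl ethers.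

Step 7
Reactants: 12 methyl 4-{[2,4-bis(benzyloxy)-5-chloro-3,6-dimethylbenzoyl]oxy}-2-hydroxy-3,6-dimethylbenzoate
Product: 13 methyl 4-[(5-chloro-2,4-dihydroxy-3,6-dimethylbenzoyl)oxy]-2-hydroxy-3,6-dimethylbenzoate
Conditions: H2 (1 atm), 10% Pd/C, EtOAc, rt
Reagents that add atoms: none
Why: Hydrogenolysis of benzyl aryl ethers in neutral ethyl acetate should free both ring A phenols; the electron-rich aryl chloride flanked by two ortho substituents is reduced much more slowly without base and both esters are inert, so the reaction is stopped after uptake of two equivalents of hydrogen.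

**Compound list**

1 | 2,4-dihydroxy-3,6-dimethylbenzaldehyde | Cc1cc(O)c(C)c(O)c1C=O | starting material
2 | 5-chloro-2,4-dihydroxy-3,6-dimethylbenzaldehyde | Cc1c(Cl)c(O)c(C)c(O)c1C=O | intermediate
3 | 2,4-bis(benzyloxy)-5-chloro-3,6-dimethylbenzaldehyde | Cc1c(Cl)c(OCc2ccccc2)c(C)c(OCc2ccccc2)c1C=O | intermediate
4 | 2,4-bis(benzyloxy)-5-chloro-3,6-dimethylbenzoic acid | Cc1c(Cl)c(OCc2ccccc2)c(C)c(OCc2ccccc2)c1C(=O)O | intermediate
5 | methyl 2-methyl-3-oxobutanoate (racemic) | COC(=O)C(C)C(C)=O | starting material
6 | 2,4-bis(benzyloxy)-5-chloro-3,6-dimethylbenzoyl chloride (formed in the flask) | Cc1c(Cl)c(OCc2ccccc2)c(C)c(OCc2ccccc2)c1C(Cl)=O | intermediate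
7 | sodium enolate of methyl 2-methyl-3-oxobutanoate (formed in the flask) | COC(=O)C(C)=C(C)[O-].[Na+] | intermediate
8 | methyl (E)-3-{[2,4-bis(benzyloxy)-5-chloro-3,6-dimethylbenzoyl]oxy}-2-methylbut-2-enoate | COC(=O)/C(C)=C(\C)OC(=O)c1c(C)c(Cl)c(OCc2ccccc2)c(C)c1OCc3ccccc3 | intermediate
9 | 4-methoxy-3-methyl-4-(trimethylsilyloxy)buta-1,3-dien-2-yl 2,4-bis(benzyloxy)-5-chloro-3,6-dimethylbenzoate (ketene acetal geometry as formed) | C=C(OC(=O)c1c(C)c(Cl)c(OCc2ccccc2)c(C)c1OCc3ccccc3)C(C)=C(OC)O[Si](C)(C)C | intermediate
10 | methyl but-2-ynoate | CC#CC(=O)OC | starting material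
11 | methyl 4-{[2,4-bis(benzyloxy)-5-chloro-3,6-dimethylbenzoyl]oxy}-6-methoxy-2,5-dimethyl-6-(trimethylsilyloxy)cyclohexa-1,4-diene-1-carboxylate (racemic, formed in the flask) | COC(=O)C1=C(C)CC(OC(=O)c2c(C)c(Cl)c(OCc3ccccc3)c(C)c2OCc4ccccc4)=C(C)C1(OC)O[Si](C)(C)C | intermediate
12 | methyl 4-{[2,4-bis(benzyloxy)-5-chloro-3,6-dimethylbenzoyl]oxy}-2-hydroxy-3,6-dimethylbenzoate | COC(=O)c1c(C)cc(OC(=O)c2c(C)c(Cl)c(OCc3ccccc3)c(C)c2OCc4ccccc4)c(C)c1O | intermediate
13 | methyl 4-[(5-chloro-2,4-dihydroxy-3,6-dimethylbenzoyl)oxy]-2-hydroxy-3,6-dimethylbenzoate | COC(=O)c1c(C)cc(OC(=O)c2c(C)c(Cl)c(O)c(C)c2O)c(C)c1O | target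

**Count**

Total steps: 7. Longest linear sequence: 7 steps (1 to 13).

**Steps most likely to fail**

Step 6. The cycloaddition of the acyloxy diene with the β-methyl ynoate may be slower than thermal O-to-C silyl migration or adventitious hydrolysis of the ketene acetal, so that the diene is consumed without ring closure. The fallback sets out from 9 and replaces the alkyne by the more electrophilic allene methyl buta-2,3-dienoate (commercial), whose conjugated double bond should react in toluene at 20–60 °C with the same polarity (C5 to the central allene carbon, C2 to the α-carbon). This gives methyl 4-{[2,4-bis(benzyloxy)-5-chloro-3,6-dimethylbenzoyl]oxy}-2-methoxy-3-methyl-6-methylidene-2-(trimethylsilyloxy)cyclohex-3-ene-1-carboxylate F1 as a mixture of diastereomers. Dilute HCl in THF opens the acetal to the ketone, and Et3N moves the exocyclic double bond into the ring, so that the fallback comes back to the route at 12.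

Step 5. The lithium dienolate may expel the ring A carboxylate (β-elimination to an allenoate) or pass its acyl group to another molecule, or the base may deprotonate the ring A C6 methyl group before silylation is complete. The fallback sets out from 5 and carries the C4 oxygen as a silyl ether, ring A being attached only after ring B exists. Compound 5 is silylated (Me3SiCl, Et3N) to methyl 2-methyl-3-(trimethylsilyloxy)but-2-enoate F2, which with LiN(i-Pr)2 and Me3SiCl at −78 °C gives 1-methoxy-2-methyl-1,3-bis(trimethylsilyloxy)buta-1,3-diene F3. Heating F3 with 10 gives the cycloadduct methyl 6-methoxy-2,5-dimethyl-4,6-bis(trimethylsilyloxy)cyclohexa-1,4-diene-1-carboxylate F4, which dilute acid converts to methyl 2,4-dihydroxy-3,6-dimethylbenzoate F5. Acid chloride 6, made from 4 as in step 4, then acylates the C4 hydroxyl of F5 (Et3N, 4-(dimethylamino)pyridine cat., CH2Cl2), the C2 hydroxyl being held in a hydrogen bond to the ester, and the fallback comes back to the route at 12.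

Step 4. The di-ortho-substituted acid chloride may acylate the enolate slowly or on carbon, leaving time for loss of the ortho benzyl ether to HCl or for enolate self-condensation. The fallback sets out from 4 and forms the enol ester C–O bond by conjugate addition instead of acylation. The carboxylate of 4 (K2CO3 or 1,4-diazabicyclo[2.2.2]octane, MeCN) is added to the central carbon of commercial ethyl 2-methylbuta-2,3-dienoate to give ethyl 3-{[2,4-bis(benzyloxy)-5-chloro-3,6-dimethylbenzoyl]oxy}-2-methylbut-3-enoate F6. Its doubly activated C2–H is removed by LiN(i-Pr)2 in the presence of Me3SiCl to give 4-ethoxy-3-methyl-4-(trimethylsilyloxy)buta-1,3-dien-2-yl 2,4-bis(benzyloxy)-5-chloro-3,6-dimethylbenzoate F7. Under the conditions of step 6, F7 and 10 should give the cycloadduct methyl 4-{[2,4-bis(benzyloxy)-5-chloro-3,6-dimethylbenzoyl]oxy}-6-ethoxy-2,5-dimethyl-6-(trimethylsilyloxy)cyclohexa-1,4-diene-1-carboxylate F8, which loses ethanol in place of methanol, and the fallback comes back to the route at 12.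

**Further compounds**

F1 | step 6 | methyl 4-{[2,4-bis(benzyloxy)-5-chloro-3,6-dimethylbenzoyl]oxy}-2-methoxy-3-methyl-6-methylidene-2-(trimethylsilyloxy)cyclohex-3-ene-1-carboxylate (mixture of diastereomers) | COC(=O)C1C(=C)CC(OC(=O)c2c(C)c(Cl)c(OCc3ccccc3)c(C)c2OCc4ccccc4)=C(C)C1(OC)O[Si](C)(C)C
F2 | step 5 | methyl 2-methyl-3-(trimethylsilyloxy)but-2-enoate (E/Z mixture) | COC(=O)C(C)=C(C)O[Si](C)(C)C
F3 | step 5 | 1-methoxy-2-methyl-1,3-bis(trimethylsilyloxy)buta-1,3-diene | C=C(O[Si](C)(C)C)C(C)=C(OC)O[Si](C)(C)C
F4 | step 5 | methyl 6-methoxy-2,5-dimethyl-4,6-bis(trimethylsilyloxy)cyclohexa-1,4-diene-1-carboxylate (racemic) | COC(=O)C1=C(C)CC(O[Si](C)(C)C)=C(C)C1(OC)O[Si](C)(C)C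
F5 | step 5 | methyl 2,4-dihydroxy-3,6-dimethylbenzoate | COC(=O)c1c(C)cc(O)c(C)c1O
F6 | step 4 | ethyl 3-{[2,4-bis(benzyloxy)-5-chloro-3,6-dimethylbenzoyl]oxy}-2-methylbut-3-enoate (racemic) | CCOC(=O)C(C)C(=C)OC(=O)c1c(C)c(Cl)c(OCc2ccccc2)c(C)c1OCc3ccccc3
F7 | step 4 | 4-ethoxy-3-methyl-4-(trimethylsilyloxy)buta-1,3-dien-2-yl 2,4-bis(benzyloxy)-5-chloro-3,6-dimethylbenzoate | C=C(OC(=O)c1c(C)c(Cl)c(OCc2ccccc2)c(C)c1OCc3ccccc3)C(C)=C(OCC)O[Si](C)(C)C
F8 | step 4 | methyl 4-{[2,4-bis(benzyloxy)-5-chloro-3,6-dimethylbenzoyl]oxy}-6-ethoxy-2,5-dimethyl-6-(trimethylsilyloxy)cyclohexa-1,4-diene-1-carboxylate (racemic) | COC(=O)C1=C(C)CC(OC(=O)c2c(C)c(Cl)c(OCc3ccccc3)c(C)c2OCc4ccccc4)=C(C)C1(OCC)O[Si](C)(C)C
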